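In a one-step world one constant would describe a whole run, so we try that as a tool. At fixed catalyst we treat the reagent as pseudo-first-order, one reagent spent per target formed, and call ln[c(reagent) charged / c(reagent) left], divided by time, the reagent constant.

in all of them: free catalyst 1.3 mol%
- dawn: substrate 0.050 M; reagent 0.60 equiv; run made earlier
- midnight: substrate 0.050 M; reagent 0.90 equiv; run made earlier
- noon: substrate 0.075 M; reagent 1.2 equiv; run made earlier
- flask: substrate 0.050 M; reagent 1.20 equiv; time 6.0 d

- dawn (time / d: target / %, substrate / %): 0.625: 7.2, 92.0; 1.04: 11.3, 86.7; 2.08: 19.5, 78.2; 4.00: 33.8, 65.9; 8.00: 49.0, 49.9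
- midnight (time / d: target / %, substrate / %): 0.625: 9.7, 89.5; 1.04: 14.8, 84.9; 2.08: 28.3, 70.9; 4.00: 47.0, 51.9; 8.00: 70.7, 28.0
- noon (time / d: target / %, substrate / %): 1.25: 28.5, 70.2; 3.00: 58.7, 39.4; 4.00: 72.6, 26.3; 6.00: 91.2, 6.8; 8.00: 100.0, 0.4

(readings scatter by 0.5 percentage points)

- the earlier runs were read with a standard deviation of 0.5 percentage points

- amount of target in the flask at 6.0 d, in percent of the substrate charged
- amount of substrate in the flask at 6.0 d, in percent of the substrate charged

Dawn at 8.00 d reads 0.212 d⁻¹ and midnight reads 0.192 d⁻¹, less at the larger charge. The reagent charges of dawn, midnight and the flask are evenly spaced, so we extend the reciprocal in a straight line and freeze, as our own reckoning, 0.176 d⁻¹, the flask's reagent constant. That gives target 78.3% and substrate 21.7%.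

Now turn the question round: for the substrate to be finished at 6.0 d, the reagent left would be the charge less one equivalent, which asks for 0.299 d⁻¹, or 1.70 times ours. Noon, with 1.50 times the flask's catalyst concentration, reads 0.238 d⁻¹ at that time, lower than that. We expect an unfinished flask.

The forecast takes a constant of about 0.17 per day for the flask. It reads the constant per unit catalyst as falling while reagent rises, “which suggests mild saturation”, and gives target 76.5% (72% to 81%) and substrate 22.5% (18% to 27%).

The flask gives target 77.3% and substrate 21.3%, inside both ranges.

    reagent + catalyst intermediate A ⇌ catalyst intermediate B (K = 1600 M⁻¹, k = 15.1 M⁻¹ h⁻¹)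
    target → over-reaction product (k = 3.38 × 10⁻⁵ h⁻¹)
    catalyst intermediate B ⇌ by-product + catalyst intermediate C (K = 0.180 M, k = 4.90 h⁻¹)
    substrate + free catalyst → catalyst intermediate A (k = 229 M⁻¹ h⁻¹)
    catalyst intermediate C → free catalyst + target (k = 4.37 h⁻¹)

Read back from its target, with one reagent spent per target formed, the flask's reagent constant is 0.172 d⁻¹, close to the frozen 0.176 d⁻¹. Carried to a neighbour flask, the same charge read at 4.0 d, the frozen constant gives target 60.7%, and that neighbour holds target 58.8%. The flask has not come to rest at 6.0 d: at 60.0 d its target stands at 95.5%, its substrate at 0%, its reagent at 16.7% of its own charge, and its over-reaction product at 4.46%.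

The runs are calculated for an exercise; noise was put on by code.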